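**Retrosynthetic overview**
- Esters last: cut the tertiary 4α-acetate, then the secondary 3β-angelate, back to the 3β,4α-diol of eudesm-7(11)-en-8-one.
- The trans-diequatorial diol comes from the 4α-hydroxy-3-ketone by axial hydride delivery. That ketol comes from the 3-ene by α-face ketohydroxylation.
- Key disconnection C5–C10: eudesma-3,7(11)-dien-8-one opens to achiral germacrone. In the forward direction a confined chiral acid protonates C1 of one planar-chiral conformer, and the transannular cation–olefin closure copies the germacrane-to-eudesmane step of the biosynthesis.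
- Ring order: the ten-membered ring comes with germacrone (nature's farnesyl C1–C10 closure). The single C5–C10 bond then makes rings A and B at the same time and sets C5 and C10. C4 and C3 follow by substrate control.

Assumption: germacrone, a bulk isolate of zedoary and zdravets oils, is taken as a cheap commercial material, and the catalyst antipode in step 1 is the one that a first screen shows to give the (5R,10R) series.

**Step 1**
Reactants: 1 germacrone, (1(10)E,4E)-germacra-1(10),4,7(11)-trien-8-one
Product: 3 (5R,10R)-eudesma-3,7(11)-dien-8-one (5α-H; 10β-CH3), via 8-oxoeudesm-7(11)-en-4-yl cation 2 (not isolated)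
Conditions: IDPi (confined N-triflyl imidodiphosphorimidate built from two 3,3'-diaryl-BINOL units, 5 mol%; enantiomer as required for 3), (CF3)3COH/CHCl3 1:1, 0 °C, 48 h; AgNO3–SiO2 chromatography
Reagents that add atoms: none
Why: Proposed new method: achiral 1 exists as two planar-chiral crossed conformers that should interconvert within minutes at this temperature, so a confined chiral acid that hydrogen-bonds to the C8 carbonyl and protonates C1 of only one of them funnels all material (dynamic kinetic asymmetric transformation) through the chair–chair transannular cation–olefin cyclization, in which both E-alkenes add anti and so fix 5α-H and 10β-CH3 (5R,10R), after which the counter-anion, still lying over the C1–C2–C3 edge, removes the axial H-3α of cation 2 to give the 3-ene; the closest known reaction types are the racemic acid-induced germacrone-to-selinadienone cyclization and the imidodiphosphorimidate-catalysed asymmetric proton-initiated polyene cyclization.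

**Step 2**
Reactants: 3 (5R,10R)-eudesma-3,7(11)-dien-8-one
Product: 4 (4S,5R,10R)-4α-hydroxyeudesm-7(11)-ene-3,8-dione
Conditions: RuCl3 (1 mol%), 2KHSO5·KHSO4·K2SO4, NaHCO3, EtOAc/MeCN/H2O 6:6:1, 20 °C, 15 min
Reagents that add atoms: potassium peroxymonosulfate (KHSO5), [K+].[O-]S(=O)(=O)OO
Why: RuO4-catalysed ketohydroxylation, in which RuO4 made in situ adds [3+2] to the only electron-rich alkene from the α-face opposite the axial 10β-methyl and the ruthenate ester is oxidised on to the α-ketol, which sets C4 as 4α-OH/4β-CH3 (4S) while the tetrasubstituted electron-poor 7(11)-enone alkene is left alone.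

**Step 3**
Reactants: 4 (4S,5R,10R)-4α-hydroxyeudesm-7(11)-ene-3,8-dione
Product: 5 (3S,4S,5R,10R)-3β,4α-dihydroxyeudesm-7(11)-en-8-one
Conditions: NaBH4, MeOH/CH2Cl2 1:1, −78 °C
Reagents that add atoms: none
Why: Chemo- and diastereoselective borohydride reduction, in which the saturated α-oxygenated C3 ketone reacts far faster than the hindered cross-conjugated C8 enone and the small hydride enters axially from the α-face because the equatorial path is blocked by the axial 4β-methyl, giving the equatorial 3β-alcohol (3S).

**Step 4**
Reactants: 5 (3S,4S,5R,10R)-3β,4α-dihydroxyeudesm-7(11)-en-8-one; 6 angelic acid, (Z)-2-methylbut-2-enoic acid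
Product: 8 (3S,4S,5R,10R)-3β-angeloyloxy-4α-hydroxyeudesm-7(11)-en-8-one, via angelic 2,4,6-trichlorobenzoic anhydride 7 (not isolated)
Conditions: 6, 2,4,6-Cl3C6H2COCl, Et3N, PhMe, 20 °C, 1 h; then 5, 80 °C
Reagents that add atoms: none
Why: Yamaguchi-type mixed-anhydride esterification run without DMAP, in which only the secondary equatorial 3β-OH is acylated, the tertiary 4α-OH stays inert, the lack of a nucleophilic catalyst keeps the Z geometry of the angelate, and no stereocentre is touched.

**Step 5**
Reactants: 8 (3S,4S,5R,10R)-3β-angeloyloxy-4α-hydroxyeudesm-7(11)-en-8-one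
Product: 9 (3S,4S,5R,10R)-4α-acetoxy-3β-angeloyloxyeudesm-7(11)-en-8-one (CNP0141494.1)
Conditions: Ac2O (3 equiv), Sc(OTf)3 (2 mol%), MeCN, −20 °C
Reagents that add atoms: acetic anhydride, CC(=O)OC(C)=O
Why: Sc(OTf)3-catalysed acylation of a tertiary alcohol, which is fast at low temperature, leaves the C4–O bond intact (4S retained), avoids the base-induced O3-to-O4 acyl shift by working in a non-basic medium, and is protected from ionisation or elimination by the electron-withdrawing 3β-acyloxy neighbour.

**Compound list**
1 | germacrone, (1(10)E,4E)-germacra-1(10),4,7(11)-trien-8-one | C/C1=C\CC(=C(C)C)C(=O)C/C(C)=C/CC1 | starting material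
2 | 8-oxoeudesm-7(11)-en-4-yl cation (5α-H, 10β-CH3; ion pair with the catalyst anion) | C[C+]1CCC[C@]2(C)CC(=O)C(=C(C)C)C[C@@H]12 | intermediate
3 | (5R,10R)-eudesma-3,7(11)-dien-8-one | CC1=CCC[C@]2(C)CC(=O)C(=C(C)C)C[C@@H]12 | intermediate
4 | (4S,5R,10R)-4α-hydroxyeudesm-7(11)-ene-3,8-dione | O=C1CC[C@]2(C)CC(=O)C(=C(C)C)C[C@H]2[C@]1(C)O | intermediate
5 | (3S,4S,5R,10R)-3β,4α-dihydroxyeudesm-7(11)-en-8-one | O[C@H]1CC[C@]2(C)CC(=O)C(=C(C)C)C[C@H]2[C@]1(C)O | intermediate
6 | angelic acid, (Z)-2-methylbut-2-enoic acid | C/C=C(/C)C(=O)O | starting material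
7 | angelic 2,4,6-trichlorobenzoic anhydride | C/C=C(/C)C(=O)OC(=O)c1c(Cl)cc(Cl)cc1Cl | intermediate
8 | (3S,4S,5R,10R)-3β-angeloyloxy-4α-hydroxyeudesm-7(11)-en-8-one | C/C=C(/C)C(=O)O[C@H]1CC[C@]2(C)CC(=O)C(=C(C)C)C[C@H]2[C@]1(C)O | intermediate
9 | (3S,4S,5R,10R)-4α-acetoxy-3β-angeloyloxyeudesm-7(11)-en-8-one | C/C=C(/C)C(=O)O[C@H]1CC[C@]2(C)CC(=O)C(=C(C)C)C[C@H]2[C@]1(C)OC(C)=O | target

Total step count: 5. Longest linear sequence: 5 (1 → 3 → 4 → 5 → 8 → 9).

**The three steps most likely to fail are 1, 5 and 2.**

**Step 1.** Neither the enantioselectivity nor the site of proton loss (3-ene against the 4(15)- and 4-ene isomers) has been shown for this substrate. The product can also be re-protonated by the catalyst.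

The fallback sets out from 1 and comes back at 3. It stores the absolute configuration in an epoxide instead of in a proton transfer.
- The more reactive 1(10)-alkene is epoxidised with the D-fructose-derived Shi ketone and KHSO5. This again draws on the fast conformer exchange and gives (1R,10R)-1,10-epoxygermacrone F1.
- BF3·OEt2 in CH2Cl2 at −78 °C opens F1 at C10 with anti attack of C5 and loss of H-3. This gives 1β-hydroxy-5αH-eudesma-3,7(11)-dien-8-one F2.
- 1,1'-Thiocarbonyldiimidazole converts F2 into its 1β-O-(imidazol-1-ylthiocarbonyl) derivative F3.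
- Bu3SnH/AIBN in toluene at 80 °C (Barton–McCombie deoxygenation) removes the extra oxygen and delivers 3.

**Step 5.** The tertiary, neopentyl-like 4α-OH may acetylate too slowly. A small share of migrated 3-OH/4-angelate would then be acetylated faster and give the wrong diester.

The fallback sets out from 4 and comes back at 9. It reverses the order in which the two esters are put on.
- The ketol 4 has no free neighbouring hydroxyl that could take over the acyl group. It is acetylated with Ac2O/DMAP/Et3N at 40 °C to give 4α-acetoxyeudesm-7(11)-ene-3,8-dione F5.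
- The C3 ketone is reduced under non-basic conditions with Zn(BH4)2 in Et2O at −20 °C. This gives 4α-acetoxy-3β-hydroxyeudesm-7(11)-en-8-one F6.
- F6 is esterified with pre-formed anhydride 7, without excess base, to give 9.

**Step 2.** RuO4 may cleave the C3–C4 bond of the ketol or attack the isopropylidene group.

The fallback sets out from 3 and comes back at 4. It separates C–O bond formation from the oxidation to the ketone.
- OsO4 (cat.)/N-methylmorpholine N-oxide in acetone/water dihydroxylates the 3-ene from the α-face. This gives 3α,4α-dihydroxyeudesm-7(11)-en-8-one F4.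
- SO3·pyridine/DMSO/Et3N (Parikh–Doering oxidation) oxidises only the secondary axial 3α-OH and gives 4.

**Further compounds**
F1 | step 1 | (1R,10R)-1,10-epoxygermacrone | C/C1=C\CC(=C(C)C)C(=O)C[C@@]2(C)O[C@@H]2CC1
F2 | step 1 | 1β-hydroxy-5αH-eudesma-3,7(11)-dien-8-one | CC1=CC[C@@H](O)[C@]2(C)CC(=O)C(=C(C)C)C[C@@H]12
F3 | step 1 | 1β-O-(imidazol-1-ylthiocarbonyl) derivative of F2 | CC1=CC[C@@H](OC(=S)n3ccnc3)[C@]2(C)CC(=O)C(=C(C)C)C[C@@H]12
F4 | step 2 | 3α,4α-dihydroxyeudesm-7(11)-en-8-one | O[C@@H]1CC[C@]2(C)CC(=O)C(=C(C)C)C[C@H]2[C@]1(C)O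
F5 | step 5 | 4α-acetoxyeudesm-7(11)-ene-3,8-dione | O=C1CC[C@]2(C)CC(=O)C(=C(C)C)C[C@H]2[C@]1(C)OC(C)=O
F6 | step 5 | 4α-acetoxy-3β-hydroxyeudesm-7(11)-en-8-one | O[C@H]1CC[C@]2(C)CC(=O)C(=C(C)C)C[C@H]2[C@]1(C)OC(C)=O
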